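**Retrosynthetic overview**
1. Feature: O1, the only heteroatom of ring C, sits between C8a of ring A and C2. Removing O1 contracts ring C to a cyclopentane with a direct C8a–C2 bond. This is a 3-arylindan-1-one whose carbonyl carbon is flavan C2 and whose C3 is flavan C4.
2. Late disconnections on the (2S,4R), 2,4-trans flavan: the acyl C–C bond on the phloroglucinol ring (ring D) comes from an aryllithium and a Weinreb amide. The C2–ring B bond comes from an arylzinc and the ring C oxocarbenium ion, made from the lactone through its lactol acetate.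
3. Key disconnection: the O1–C8a bond, by Baeyer–Villiger oxygen insertion. During the oxidation the two free CH positions of ring D carry bromine as a shield. One bromine later serves as the acylation handle and the other leaves in the final hydrogenolysis.
4. The indanone arises by forming C4–C4a in an asymmetric reductive Heck cyclisation of a 2'-bromochalcone, itself made by Claisen–Schmidt condensation of two benzylated building blocks.
5. Ring order: the five-membered carbocycle is formed first and sets C4, then it is expanded to the six-membered ring C. Rings A, B, D and the chain phenyl are bought.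

Key step: step 7

Assumption: (R)-3,5-Xyl-MeOBIPHEP, i.e. (R)-(6,6'-dimethoxybiphenyl-2,2'-diyl)bis[bis(3,5-dimethylphenyl)phosphane], is taken to give the R-configured indanone in step 5; the product needed corresponds in space to (S)-3-phenylindan-1-one (the descriptor changes because the trioxygenated aryl group outranks C3a), and if the hindered substrate responds in the opposite sense the equally available (S)-ligand is used.

Step 1
Reactants: 1 3-hydroxyacetophenone
Product: 2 1-[3-(benzyloxy)phenyl]ethan-1-one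
Conditions: BnBr (1.1 equiv), K2CO3, acetone, reflux
Reagents that add atoms: benzyl bromide, BrCc1ccccc1
Why: Williamson ether synthesis, in which the phenoxide formed by K2CO3 displaces bromide from benzyl bromide by SN2 and the weak base leaves the methyl ketone alone.

Step 2
Reactants: 2 1-[3-(benzyloxy)phenyl]ethan-1-one
Product: 3 1-[5-(benzyloxy)-2-bromophenyl]ethan-1-one
Conditions: NBS (1.05 equiv), MeCN, rt, dark
Reagents that add atoms: N-bromosuccinimide, O=C1CCC(=O)N1Br
Why: Electrophilic aromatic bromination, in which NBS in polar MeCN acts as an ionic bromine donor and attacks para to the benzyloxy group (ortho to acetyl), as known for 3-alkoxyacetophenones, while the absence of acid and light keeps the α-carbon and the benzylic CH2 unreacted.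

Step 3
Reactants: 4 2,4,6-trihydroxybenzaldehyde
Product: 5 2,4,6-tris(benzyloxy)benzaldehyde
Conditions: BnBr (3.6 equiv), K2CO3 (4 equiv), DMF, 60 °C
Reagents that add atoms: benzyl bromide, BrCc1ccccc1
Why: Threefold Williamson ether synthesis, in which the formyl group lowers the carbon nucleophilicity of the phloroglucinol so that O-alkylation should prevail, and warming completes the two hydrogen-bonded ortho hydroxyls.

Step 4
Reactants: 3 1-[5-(benzyloxy)-2-bromophenyl]ethan-1-one; 5 2,4,6-tris(benzyloxy)benzaldehyde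
Product: 7 (E)-1-[5-(benzyloxy)-2-bromophenyl]-3-[2,4,6-tris(benzyloxy)phenyl]prop-2-en-1-one, via aldol adduct 6 (not isolated)
Conditions: KOH, EtOH/THF, rt → 40 °C
Reagents that add atoms: none
Why: Claisen–Schmidt condensation, in which only ketone 3 can enolise, its enolate adds to the non-enolisable aldehyde 5, and E1cB loss of water from 6 gives the conjugated enone as the less strained E isomer.

Step 5
Reactants: 7 (E)-1-[5-(benzyloxy)-2-bromophenyl]-3-[2,4,6-tris(benzyloxy)phenyl]prop-2-en-1-one
Product: 8 (R)-6-(benzyloxy)-3-[2,4,6-tris(benzyloxy)phenyl]indan-1-one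
Conditions: Pd(OAc)2 (5 mol %), (R)-3,5-Xyl-MeOBIPHEP (7 mol %), HCO2H (2 equiv), i-Pr2NEt (4 equiv), ethylene glycol/DMF, 90 °C
Reagents that add atoms: none
Why: Asymmetric intramolecular reductive Heck reaction, known for 2'-bromochalcones: zerovalent palladium inserts into C–Br, the aryl carbon joins the β-carbon (formal 5-endo-trig) in the enantio-determining insertion where the chiral bisphosphine selects the enone face and sets C3 (flavan C4) as R, formate reduces the palladium enolate, and the ammonium salt in glycol pulls bromide off palladium so that the selective cationic pathway operates.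

Step 6
Reactants: 8 (R)-6-(benzyloxy)-3-[2,4,6-tris(benzyloxy)phenyl]indan-1-one
Product: 9 (R)-6-(benzyloxy)-3-[2,4,6-tris(benzyloxy)-3,5-dibromophenyl]indan-1-one
Conditions: NBS (2.1 equiv), CH2Cl2, 0 °C → rt, dark
Reagents that add atoms: N-bromosuccinimide, O=C1CCC(=O)N1Br
Why: Electrophilic aromatic bromination, in which the 1,3,5-trioxygenated ring D is by far the most nucleophilic arene (ring A is deactivated by the carbonyl), so two equivalents of NBS should fill exactly the two positions where a peracid would otherwise hydroxylate.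

Step 7
Reactants: 9 (R)-6-(benzyloxy)-3-[2,4,6-tris(benzyloxy)-3,5-dibromophenyl]indan-1-one
Product: 11 (R)-7-(benzyloxy)-4-[2,4,6-tris(benzyloxy)-3,5-dibromophenyl]chroman-2-one, via Criegee adduct 10 (not isolated)
Conditions: mCPBA (3 equiv), TsOH·H2O (0.3 equiv), CH2Cl2, 0–4 °C, dark
Reagents that add atoms: 3-chloroperoxybenzoic acid, O=C(OO)c1cccc(Cl)c1
Why: The acid-activated C1 carbonyl adds the peracid to give Criegee adduct 10, and the C1–C7a bond lying antiperiplanar to the O–O bond shifts from carbon to oxygen as 3-chlorobenzoate leaves, which creates the O1–C8a bond and turns C1 into the lactone carbon C2. The closest known reaction is the Baeyer–Villiger oxidation of 1-indanones, 3-aryl-1-indanones included, to 3,4-dihydrocoumarins with mCPBA and a sulfonic acid. Ring C is not closed by a cyclisation but arises by one-atom expansion of the five-membered carbocycle through this 1,2-shift. No stereocentre is formed, and indanone C3 (flavan C4) is β to the carbonyl, takes no part in the bond changes and keeps its R configuration. The regioselectivity needed is aryl over methylene migration, which the better cation-stabilising sp2 carbon C7a with its ortho alkyl branch should win over the primary C2, the 6-benzyloxy group being meta to C7a so that it leaves the ketone electrophilic. The chemoselectivity needed is ketone over arene oxidation, secured by the two bromine atoms that occupy the only free positions of ring D and twist its benzyloxy groups out of conjugation, and by the carbonyl (later acyloxy) group that deactivates ring A.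

Step 8
Reactants: 11 (R)-7-(benzyloxy)-4-[2,4,6-tris(benzyloxy)-3,5-dibromophenyl]chroman-2-one
Product: 13 (4R)-7-(benzyloxy)-4-[2,4,6-tris(benzyloxy)-3,5-dibromophenyl]chroman-2-ol (both C2 epimers), via aluminium hemiacetal 12 (not isolated)
Conditions: i-Bu2AlH (1.15 equiv), toluene/CH2Cl2, −78 °C; aq. potassium sodium tartrate
Reagents that add atoms: diisobutylaluminium hydride, CC(C)C[AlH]CC(C)C (aluminium and isobutyl groups in 12 only)
Why: Partial lactone reduction, known for 4-aryl-3,4-dihydrocoumarins, in which one hydride adds and the tetrahedral aluminium hemiacetal 12 persists at −78 °C until hydrolysis, while aryl bromides and benzyl ethers are inert.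

Step 9
Reactants: 13 (4R)-7-(benzyloxy)-4-[2,4,6-tris(benzyloxy)-3,5-dibromophenyl]chroman-2-ol
Product: 14 (4R)-7-(benzyloxy)-4-[2,4,6-tris(benzyloxy)-3,5-dibromophenyl]chroman-2-yl acetate (both C2 epimers)
Conditions: Ac2O, pyridine, 4-(dimethylamino)pyridine (cat.), CH2Cl2, 0 °C → rt
Reagents that add atoms: acetic anhydride, CC(=O)OC(C)=O
Why: O-acylation of the cyclic hemiacetal, the dominant tautomer of chroman-2-ols, installs a leaving group at C2 whose configuration does not matter because it is lost on ionisation.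

Step 10
Reactants: 14 (4R)-7-(benzyloxy)-4-[2,4,6-tris(benzyloxy)-3,5-dibromophenyl]chroman-2-yl acetate; 15 1-(benzyloxy)-4-bromobenzene
Product: 19 (2S,4R)-7-(benzyloxy)-2-[4-(benzyloxy)phenyl]-4-[2,4,6-tris(benzyloxy)-3,5-dibromophenyl]chroman, via Grignard reagent 16 (not isolated), via arylzinc bromide 17 (not isolated), via oxocarbenium triflate 18 (not isolated)
Conditions: 15, Mg, THF, 40 °C; ZnBr2, 0 °C → rt; 14 in CH2Cl2, then Me3SiOTf (1.3 equiv), −78 → −40 °C
Reagents that add atoms: magnesium, [Mg]; zinc dibromide, Br[Zn]Br; trimethylsilyl trifluoromethanesulfonate, C[Si](C)(C)OS(=O)(=O)C(F)(F)F (their atoms stay in 16, 17 and 18 only)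
Why: Lewis-acid-mediated substitution of a lactol acetate by an arylzinc reagent (oxocarbenium arylation of the C-aryl glycoside type), in which Me3SiOTf ionises 14 to 18 and the aryl group should enter anti to the very bulky C4 aryl group, since both steric shielding in the pseudoaxial conformer and axial attack on the pseudoequatorial conformer lead to the 2,4-trans product and set C2 as S.

Step 11
Reactants: 20 9-phenylnonanoic acid
Product: 22 N-methoxy-N-methyl-9-phenylnonanamide, via acyl imidazole 21 (not isolated)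
Conditions: 1,1'-carbonyldiimidazole (1.1 equiv), CH2Cl2, rt; then MeNH(OMe)·HCl, rt
Reagents that add atoms: 1,1'-carbonyldiimidazole, O=C(n1ccnc1)n1ccnc1 (imidazolyl group in 21 only); N,O-dimethylhydroxylamine hydrochloride, CNOC.Cl
Why: Standard Weinreb amide synthesis, in which the acid is activated as acyl imidazole 21 with loss of CO2 and the hydroxylamine salt then displaces imidazole.

Step 12
Reactants: 19 (2S,4R)-7-(benzyloxy)-2-[4-(benzyloxy)phenyl]-4-[2,4,6-tris(benzyloxy)-3,5-dibromophenyl]chroman; 22 N-methoxy-N-methyl-9-phenylnonanamide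
Product: 25 1-{2,4,6-tris(benzyloxy)-3-bromo-5-[(2S,4R)-7-(benzyloxy)-2-[4-(benzyloxy)phenyl]chroman-4-yl]phenyl}-9-phenylnonan-1-one, via aryllithium 23 (not isolated), via lithium hemiaminal 24 (not isolated)
Conditions: n-BuLi (1.05 equiv), THF, −78 °C; 22, −78 → −40 °C; AcOH, −78 °C
Reagents that add atoms: n-butyllithium, [Li]CCCC (lithium in 23 and 24 only)
Why: Bromine–lithium exchange followed by Weinreb ketone synthesis, in which the two bromines are equivalent by rotation about the C4–aryl bond so one equivalent of n-BuLi gives a single monolithium species flanked by two chelating benzyloxy groups, the chelated adduct 24 prevents over-addition, and the acid-free conditions avoid ionisation of the C2–O1 bond that a Friedel–Crafts acylation would risk.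

Step 13
Reactants: 25 1-{2,4,6-tris(benzyloxy)-3-bromo-5-[(2S,4R)-7-(benzyloxy)-2-[4-(benzyloxy)phenyl]chroman-4-yl]phenyl}-9-phenylnonan-1-one
Product: 26 (+)-myristinin D, 1-{2,4,6-trihydroxy-3-[(2S,4R)-7-hydroxy-2-(4-hydroxyphenyl)chroman-4-yl]phenyl}-9-phenylnonan-1-one
Conditions: H2 (1 atm), 10% Pd/C, NaOAc (1.5 equiv), THF/MeOH, rt
Reagents that add atoms: none
Why: Catalytic hydrogenolysis should cleave the five aryl benzyl ethers and the aryl C–Br bond in one operation, with NaOAc trapping HBr so that the acid-labile C2–O1 bond is not ionised, while the hydrogen-bonded acylphloroglucinol ketone and the cyclic benzylic ether should survive at 1 atm and no stereocentre is touched.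

**Compound list**
1 | 3-hydroxyacetophenone | CC(=O)c1cccc(O)c1 | starting material
2 | 1-[3-(benzyloxy)phenyl]ethan-1-one | CC(=O)c1cccc(OCc2ccccc2)c1 | intermediate
3 | 1-[5-(benzyloxy)-2-bromophenyl]ethan-1-one | CC(=O)c1cc(OCc2ccccc2)ccc1Br | intermediate
4 | 2,4,6-trihydroxybenzaldehyde | O=Cc1c(O)cc(O)cc1O | starting material
5 | 2,4,6-tris(benzyloxy)benzaldehyde | O=Cc1c(OCc2ccccc2)cc(OCc2ccccc2)cc1OCc1ccccc1 | intermediate
6 | 1-[5-(benzyloxy)-2-bromophenyl]-3-hydroxy-3-[2,4,6-tris(benzyloxy)phenyl]propan-1-one (racemic aldol adduct, not isolated) | O=C(CC(O)c1c(OCc2ccccc2)cc(OCc2ccccc2)cc1OCc1ccccc1)c1cc(OCc2ccccc2)ccc1Br | intermediate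
7 | (E)-1-[5-(benzyloxy)-2-bromophenyl]-3-[2,4,6-tris(benzyloxy)phenyl]prop-2-en-1-one | O=C(/C=C/c1c(OCc2ccccc2)cc(OCc2ccccc2)cc1OCc1ccccc1)c1cc(OCc2ccccc2)ccc1Br | intermediate
8 | (R)-6-(benzyloxy)-3-[2,4,6-tris(benzyloxy)phenyl]indan-1-one | c1ccccc1COc1cc(OCc2ccccc2)c([C@@H]2CC(=O)c3cc(OCc4ccccc4)ccc32)c(OCc2ccccc2)c1 | intermediate
9 | (R)-6-(benzyloxy)-3-[2,4,6-tris(benzyloxy)-3,5-dibromophenyl]indan-1-one | c1ccccc1COc1c(Br)c(OCc2ccccc2)c([C@@H]2CC(=O)c3cc(OCc4ccccc4)ccc32)c(OCc2ccccc2)c1Br | intermediate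
10 | (3R)-6-(benzyloxy)-1-hydroxy-3-[2,4,6-tris(benzyloxy)-3,5-dibromophenyl]indan-1-yl 3-chloroperoxybenzoate (Criegee adduct, not isolated) | c1ccccc1COc1c(Br)c(OCc2ccccc2)c([C@@H]2CC(O)(OOC(=O)c3cccc(Cl)c3)c3cc(OCc4ccccc4)ccc32)c(OCc2ccccc2)c1Br | intermediate
11 | (R)-7-(benzyloxy)-4-[2,4,6-tris(benzyloxy)-3,5-dibromophenyl]chroman-2-one | c1ccccc1COc1c(Br)c(OCc2ccccc2)c([C@@H]2CC(=O)Oc3cc(OCc4ccccc4)ccc32)c(OCc2ccccc2)c1Br | intermediate
12 | diisobutylaluminium alkoxide of lactol 13 (aluminium hemiacetal, not isolated) | c1ccccc1COc1c(Br)c(OCc2ccccc2)c([C@@H]2CC(O[Al](CC(C)C)CC(C)C)Oc3cc(OCc4ccccc4)ccc32)c(OCc2ccccc2)c1Br | intermediate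
13 | (4R)-7-(benzyloxy)-4-[2,4,6-tris(benzyloxy)-3,5-dibromophenyl]chroman-2-ol (C2 epimers) | c1ccccc1COc1c(Br)c(OCc2ccccc2)c([C@@H]2CC(O)Oc3cc(OCc4ccccc4)ccc32)c(OCc2ccccc2)c1Br | intermediate
14 | (4R)-7-(benzyloxy)-4-[2,4,6-tris(benzyloxy)-3,5-dibromophenyl]chroman-2-yl acetate (C2 epimers) | c1ccccc1COc1c(Br)c(OCc2ccccc2)c([C@@H]2CC(OC(C)=O)Oc3cc(OCc4ccccc4)ccc32)c(OCc2ccccc2)c1Br | intermediate
15 | 1-(benzyloxy)-4-bromobenzene | Brc1ccc(OCc2ccccc2)cc1 | starting material
16 | [4-(benzyloxy)phenyl]magnesium bromide (not isolated) | Br[Mg]c1ccc(OCc2ccccc2)cc1 | intermediate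
17 | [4-(benzyloxy)phenyl]zinc bromide (not isolated) | Br[Zn]c1ccc(OCc2ccccc2)cc1 | intermediate
18 | (R)-7-(benzyloxy)-4-[2,4,6-tris(benzyloxy)-3,5-dibromophenyl]-3,4-dihydro-1-benzopyrylium trifluoromethanesulfonate (not isolated) | c1ccccc1COc1c(Br)c(OCc2ccccc2)c([C@@H]2CC=[O+]c3cc(OCc4ccccc4)ccc32)c(OCc2ccccc2)c1Br.[O-]S(=O)(=O)C(F)(F)F | intermediate
19 | (2S,4R)-7-(benzyloxy)-2-[4-(benzyloxy)phenyl]-4-[2,4,6-tris(benzyloxy)-3,5-dibromophenyl]chroman | c1ccccc1COc1c(Br)c(OCc2ccccc2)c([C@@H]2C[C@@H](c3ccc(OCc4ccccc4)cc3)Oc3cc(OCc4ccccc4)ccc32)c(OCc2ccccc2)c1Br | intermediate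
20 | 9-phenylnonanoic acid | OC(=O)CCCCCCCCc1ccccc1 | starting material
21 | 1-(1H-imidazol-1-yl)-9-phenylnonan-1-one (not isolated) | O=C(CCCCCCCCc1ccccc1)n1ccnc1 | intermediate
22 | N-methoxy-N-methyl-9-phenylnonanamide | CON(C)C(=O)CCCCCCCCc1ccccc1 | intermediate
23 | monolithium species from 19, lithium in place of one ring D bromine (not isolated) | c1ccccc1COc1c([Li])c(OCc2ccccc2)c([C@@H]2C[C@@H](c3ccc(OCc4ccccc4)cc3)Oc3cc(OCc4ccccc4)ccc32)c(OCc2ccccc2)c1Br | intermediate
24 | lithium hemiaminal from 23 and 22 (tetrahedral adduct, not isolated) | c1ccccc1COc1c(C(O[Li])(N(C)OC)CCCCCCCCc2ccccc2)c(OCc2ccccc2)c([C@@H]2C[C@@H](c3ccc(OCc4ccccc4)cc3)Oc3cc(OCc4ccccc4)ccc32)c(OCc2ccccc2)c1Br | intermediate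
25 | 1-{2,4,6-tris(benzyloxy)-3-bromo-5-[(2S,4R)-7-(benzyloxy)-2-[4-(benzyloxy)phenyl]chroman-4-yl]phenyl}-9-phenylnonan-1-one | O=C(CCCCCCCCc1ccccc1)c1c(OCc2ccccc2)c(Br)c(OCc2ccccc2)c([C@@H]2C[C@@H](c3ccc(OCc4ccccc4)cc3)Oc3cc(OCc4ccccc4)ccc32)c1OCc1ccccc1 | intermediate
26 | (+)-myristinin D, (2S,4R) | O=C(CCCCCCCCc1ccccc1)c1c(O)cc(O)c([C@@H]2C[C@@H](c3ccc(O)cc3)Oc3cc(O)ccc32)c1O | target

**Step count**
Total: 13 steps. Longest linear sequence: 11 steps (1, 2, 4–10, 12, 13) from 3-hydroxyacetophenone.

**Steps most likely to fail**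

Step 7.
- Risk: the C2 methylene may migrate in competition with the aryl carbon. The Criegee adduct may also break down so slowly that the peracid starts to attack benzyloxy-substituted rings or benzylic C–H bonds.
- Fallback: oxygen insertion at the alcohol oxidation level without any peracid. It sets out from 9 and returns at 13, replacing steps 7 and 8.
- NaBH4 in MeOH/THF reduces the ketone to (3R)-6-(benzyloxy)-3-[2,4,6-tris(benzyloxy)-3,5-dibromophenyl]indan-1-ol F1 (C1 epimers).
- Acid-catalysed perhydrolysis (ethereal H2O2 or urea·H2O2, cat. TsOH·H2O, 0 °C) exchanges the benzylic hydroxyl and gives (3R)-6-(benzyloxy)-3-[2,4,6-tris(benzyloxy)-3,5-dibromophenyl]indan-1-yl hydroperoxide F2.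
- Catalytic BF3·OEt2 in CH2Cl2 at −20 °C then triggers a Hock rearrangement. C7a shifts to oxygen as the activated hydroxyl leaves, the ring C oxocarbenium ion forms and takes the hydroxyl back up, and lactol 13 results.

Step 10.
- Risk: the neighbouring ortho-benzyloxy oxygen may capture the oxocarbenium ion with loss of a benzyl group. Proton loss from C3, incomplete facial selectivity, or Lewis-acid-induced reopening of the new C2–O1 bond with scrambling of C2 are also possible.
- Fallback: a reagent-controlled carbinol followed by SN2 ring closure instead of cation chemistry. It sets out from 11 and returns at 19, replacing steps 8–10.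
- Lactone 11 is opened with MeNH(OMe)·HCl and i-PrMgCl (THF, −20 °C) to (R)-3-[4-(benzyloxy)-2-hydroxyphenyl]-N-methoxy-N-methyl-3-[2,4,6-tris(benzyloxy)-3,5-dibromophenyl]propanamide F3.
- Excess Grignard reagent 16, whose first equivalent is consumed by the phenol, gives (R)-1-[4-(benzyloxy)phenyl]-3-[4-(benzyloxy)-2-hydroxyphenyl]-3-[2,4,6-tris(benzyloxy)-3,5-dibromophenyl]propan-1-one F4.
- Corey–Bakshi–Shibata reduction uses (S)-1-methyl-3,3-diphenyltetrahydro-1H,3H-pyrrolo[1,2-c][1,3,2]oxazaborole and BH3·SMe2. It gives (1R,3R)-1-[4-(benzyloxy)phenyl]-3-[4-(benzyloxy)-2-hydroxyphenyl]-3-[2,4,6-tris(benzyloxy)-3,5-dibromophenyl]propan-1-ol F5.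
- Intramolecular Mitsunobu etherification (PPh3, diisopropyl azodicarboxylate, THF, 0 °C) closes ring C with inversion at the carbinol carbon and gives 19.

Step 5.
- Risk: hydrodebromination or conjugate reduction of the enone may outrun the hindered insertion. Face discrimination may also be poor because the β-aryl group carries two ortho substituents.
- Fallback: the stereocentre is set by ketone reduction and then relayed by chirality transfer. It sets out from 7 and returns at 8.
- A non-reductive Heck cyclisation (Pd(OAc)2, PPh3, K2CO3, DMF, 110 °C) gives 6-(benzyloxy)-3-[2,4,6-tris(benzyloxy)phenyl]-1H-inden-1-one F6.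
- Corey–Bakshi–Shibata reduction, with the oxazaborolidine antipode chosen for this sense, gives (S)-6-(benzyloxy)-3-[2,4,6-tris(benzyloxy)phenyl]-1H-inden-1-ol F7.
- Amine base (1,4-diazabicyclo[2.2.2]octane, Et3N, THF, 60 °C) effects the known suprafacial 1,3-hydrogen shift of 3-arylindenols. The C1 hydrogen moves to the same face of C3, and tautomerisation of the enol gives 8.

**Further compounds**
F1 | step 7 | (3R)-6-(benzyloxy)-3-[2,4,6-tris(benzyloxy)-3,5-dibromophenyl]indan-1-ol (C1 epimers) | c1ccccc1COc1c(Br)c(OCc2ccccc2)c([C@@H]2CC(O)c3cc(OCc4ccccc4)ccc32)c(OCc2ccccc2)c1Br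
F2 | step 7 | (3R)-6-(benzyloxy)-3-[2,4,6-tris(benzyloxy)-3,5-dibromophenyl]indan-1-yl hydroperoxide (C1 epimers) | c1ccccc1COc1c(Br)c(OCc2ccccc2)c([C@@H]2CC(OO)c3cc(OCc4ccccc4)ccc32)c(OCc2ccccc2)c1Br
F3 | step 10 | (R)-3-[4-(benzyloxy)-2-hydroxyphenyl]-N-methoxy-N-methyl-3-[2,4,6-tris(benzyloxy)-3,5-dibromophenyl]propanamide | c1ccccc1COc1c(Br)c(OCc2ccccc2)c([C@H](CC(=O)N(C)OC)c3ccc(OCc4ccccc4)cc3O)c(OCc2ccccc2)c1Br
F4 | step 10 | (R)-1-[4-(benzyloxy)phenyl]-3-[4-(benzyloxy)-2-hydroxyphenyl]-3-[2,4,6-tris(benzyloxy)-3,5-dibromophenyl]propan-1-one | c1ccccc1COc1c(Br)c(OCc2ccccc2)c([C@H](CC(=O)c3ccc(OCc4ccccc4)cc3)c3ccc(OCc4ccccc4)cc3O)c(OCc2ccccc2)c1Br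
F5 | step 10 | (1R,3R)-1-[4-(benzyloxy)phenyl]-3-[4-(benzyloxy)-2-hydroxyphenyl]-3-[2,4,6-tris(benzyloxy)-3,5-dibromophenyl]propan-1-ol | c1ccccc1COc1c(Br)c(OCc2ccccc2)c([C@H](C[C@@H](O)c3ccc(OCc4ccccc4)cc3)c3ccc(OCc4ccccc4)cc3O)c(OCc2ccccc2)c1Br
F6 | step 5 | 6-(benzyloxy)-3-[2,4,6-tris(benzyloxy)phenyl]-1H-inden-1-one | O=C1C=C(c2c(OCc3ccccc3)cc(OCc3ccccc3)cc2OCc2ccccc2)c2ccc(OCc3ccccc3)cc21
F7 | step 5 | (S)-6-(benzyloxy)-3-[2,4,6-tris(benzyloxy)phenyl]-1H-inden-1-ol | O[C@H]1C=C(c2c(OCc3ccccc3)cc(OCc3ccccc3)cc2OCc2ccccc2)c2ccc(OCc3ccccc3)cc21
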